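I start from a neighbour of red, the same flask read early at 50 min, because I want a rule that serves it and the three flasks below.

the same everywhere: D 0.80 M; time 1.5 h

| flask | E |
|---|---|
| red | 1.60 M |
| amber | 2.10 M |
| violet | 2.70 M |

    D + E ⇌ Z + J (K1 = 1.4, k1 = 0.68 M⁻¹ h⁻¹)
    J + E ⇌ Z + X (K2 = 0.58, k2 = 0.26 M⁻¹ h⁻¹)
    Z + E ⇌ Z.E, settled at all times (K3 = 12 M⁻¹)

1. part of the D that has reacted at the end, red
2. part of the D that has reacted at the end, amber
3. part of the D that has reacted at the end, violet
4. what raising the concentration of E from its lowest to its highest value here does to the part of the D that has reacted (changes below 5 percentage points count as none) (it falls / it rises / no change)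

- Z is meant together with its Z.E
- run time (red): 1.5 h

Turn the question round: one way for E to change nothing is that red stands within 5 percentage points of complete, leaving violet no room to gain. So how much room does red leave? I follow one Z just released. At red's charge the odds of binding against staying free are 19 to one, so nearly all of it takes a further E. I assume this lasts and drop both the way back and the second step, so in this reckoning each D reacted costs two E.

Red holds 2.00 E per D, so in this reckoning E stays twice D and the D left is the charge divided by one plus the paired clock 1.63, which is twice the rate constant of the first step, times the D charged, times the time. That gives 62.0% reacted and leaves 38.0% of red's D, far from the 5 points that way needs.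

At two E per D, D is the limiting reagent of this reckoning in amber and violet, with surpluses of E of 0.500 M and 1.10 M. The ratio of E to D grows by the exponential of rate constant times surplus times time, and the D left is the surplus over that ratio minus two. I get 73.6% and 83.6%, so violet reacts further than red.

The forecast, a little lower than mine, gives 59%, 70% and 80%, says it rises, and calls the run “essentially kinetically limited”.

The simulation gives 59.8%, 70.6% and 80.2%, and it rises by 20 points. For the neighbour the clock reads 0.907, which gives 47.6% reacted, and that flask shows 46.8%. Red is not at rest at 1.5 h. At ten times the time the clock reads 16.3 and gives 94.2%, but the flask shows 71.5%, with D down from 40.2% to 28.5% and X up from 10.8% to 27.2%. The same wait takes violet from 80.2% to 91.5%.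

The numbers were chosen freely; the flask was simulated.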